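Compounds are numbered 1–40 as in the compound list after the steps. Carbons of the acetal lactone are numbered C1–C8 as in 2,7-dioxabicyclo[3.2.1]octan-3-one; carbons of the hydroazulene are numbered C1′–C8a′ as in azulene.

## Analysis of the target

Target 40 is a cis-fused decahydroazulene whose quaternary carbon C1′ is bonded to C8, the one-carbon bridge of a 2,7-dioxabicyclo[3.2.1]octan-3-one. The seven-membered ring carries a gem-dimethyl carbon (C4′) and an exocyclic methylene (C8′). The hydroazulene holds three stereocentres: the ring-fusion hydrogens at C3a′ and C8a′ are cis, the methyl group on C1′ lies on the concave face, and the bicyclic substituent lies on the convex face. The bicycle holds five: the acetal carbon C1, the acetoxy carbon C4, the bridgehead C5, the ester-bearing C6 and C8. The hydroazulenyl group on C8 lies over the lactone bridge, the ester at C6 is exo (trans to the C5–C4 bond on the tetrahydrofuran ring), and the acetoxy group at C4 points toward the O7–C6 bridge. The two sets of stereocentres meet only in the C1′–C8 bond between a quaternary and a tertiary carbon, so each set has to be controlled in the absolute sense. Sensitive groups are the 1,1-disubstituted alkene (acid moves it into the ring), the acyloxy acetal at C1 (labile to base and nucleophiles), the α-acetoxy lactone and the enolisable C6–H next to the methyl ester. The hard part is the run of three congested carbons C1′ (quaternary), C8a′ (ring fusion) and C8′ (=CH2). The strategy rests on this run: a radical at C1′, flanked by a ketone and an ester, can add to C8a′ of a 3-methylcycloheptene, and the tertiary radical left at C8′ can be oxidised with loss of a methyl hydrogen to give the methylene group.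

## Retrosynthetic reasoning

The acetate of 40 is removed first (39), then the C4–O bond (38). The α-oxygen comes last because an α-acyloxy lactone that is also an acyloxy acetal is the most fragile part of the molecule. The finished bicycle also controls the face: in 38 the hydroazulenyl group on C8 covers one face of the lactone enolate, so an electrophilic oxygen must enter from the side of the O7–C6 bridge, which is the configuration of 40.

The lactone acetal of 38 is cut at the C1–O2 bond to acid 37, a 2-methoxytetrahydrofuran with a cis acetic acid arm. The forward reaction is capture of the oxocarbenium ion by the carboxylic acid. The acetal centre equilibrates, so only the relationship between C5 and C8 matters. The acid is carried as the 2-(trimethylsilyl)ethyl ester 36, which fluoride cleaves while the methyl ester at C6 stays and no strong acid meets the methylene group.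

In 36 the C8–C5 bond is cut. It joins a neopentyl carbon to the β-carbon of an enoate. A radical tolerates this congestion, and tethering the enoate through O7 turns the addition into a 5-exo closure of bromoacetal 35 (Ueno–Stork). This gains the tetrahydrofuran and two stereocentres (C5, C8) under control of C6, which arrives as a single enantiomer in hydroxy enoate 34. Bromoacetal 35 is cut at its acetal C–O and C–Br bonds to enol ether 25 and 34.

Hydroxy enoate 34 is cut at its alkene into vinyl glycolate 30 and acrylate 33 (cross-metathesis); 33 brings the fluoride-labile ester and comes from 31 and 32. Vinyl glycolate 30 is traced to the chiral-pool hydroxy lactone 26: selenolate opening at the O–CH2 carbon (28) and selenoxide elimination create the vinyl group without touching the stereocentre.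

Enol ether 25 comes from aldehyde 23 through acetal 24, and 23 from alcohol 22. In 22 the methyl group on C1′ and the hydroxyethyl arm are traced to one ring, the lactone 19, whose carbonyl carbon is the future methyl group. Reduction to lactol 20 and Wolff–Kishner reduction turn the masked neopentyl aldehyde into CH3 and free the arm hydroxyl at once, so the two oxygenated carbons on C1′ are told apart without protecting groups. Lactone 19 arises from acetoxy ester 17 by deacetylation and lactonisation.

Ester 17 lacks the ring ketone of 14. The ketone cannot be removed through a hydrazone, because a β-keto ester would give a pyrazolone. It must also go before the acetate is cleaved, because alkoxide would open the non-enolisable β-keto ester by retro-Claisen cleavage. It is therefore reduced (15) and deoxygenated by the Barton–McCombie method (16, then 17).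

Hydroazulenone 14 is cut at the C1′–C8a′ bond, and the methylene is returned to a methyl group; this gives the open-chain keto ester 13. Both carbons are nucleophilic in polar terms (an enol carbon and an alkene carbon), so the bond is made oxidatively. The cut is made here because this one bond closes the five-membered ring, creates the quaternary centre and the ring fusion, and its termination delivers the methylene group. The forward step must give 5-exo closure, cis fusion, the acetoxyethyl arm on the convex face and elimination toward the methyl group.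

Keto ester 13 is cut between its α-carbon and the acetoxyethyl arm (alkylation of 11 with 12). Keto ester 11 is cut at its C2–C3 bond (two-carbon extension of acid 9 through acyl imidazolide 10), and 9 is the acid of ester 8.

The stereocentre of 8 is allylic and β to the ester carbonyl, the pattern a [3,3] shift creates. Ester 8 is cut at its ring alkene to diene 7 (ring-closing metathesis), and 7 at the bond between the stereocentre and the CH2CO2Me group (Johnson–Claisen rearrangement of allylic alcohol 6). A conjugate addition to a seven-membered enone was weighed for this centre and set aside: it would have to be enantioselective at a neopentyl β-carbon and would need a regiodefined enol derivative for the ring alkene. The rearrangement takes its configuration from a ketone reduction (5 to 6) and places the alkene unambiguously. Enone 5 comes from aldehyde 4 by Wittig olefination, and 4 from nitrile 3, the alkylation product of 1 with 2.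

## Alternatives that were turned down

Alternative 1: The seven-membered ring is cut at C7′–C8′ and C3a′–C4′. In the forward step a chiral dirhodium tetracarboxylate (Rh2L4 type) converts diazo ester A1 into a vinylcarbenoid that cyclopropanates the terminal alkene of diene A2; Cope rearrangement of the cis-divinylcyclopropane gives bicyclic diene ester A3.
- For: one catalytic step builds the seven-membered ring with its gem-dimethyl carbon and sets C3a′. On convergence and on the use of asymmetric catalysis for the carbocycle it is stronger than the chosen route.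
- Against: C8a′ is left as an sp2 carbon in a tetrasubstituted enoate. Its hydrogen must later be delivered cis to H3a′ next to the quaternary centre, the ester must be reduced and eliminated to the methylene group, and the second ring alkene must be hydrogenated selectively. The quaternary centre must already be present in A1 as a single enantiomer, so the catalyst meets a matched or mismatched substrate, and the carbenoid is hindered by the adjacent quaternary carbon.
- Comparison: the chosen route creates C1′, C8a′ and the methylene group in one step and never has to reduce a tetrasubstituted alkene stereoselectively.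

Alternative 2: The lactone ring is cut at C4–C5 and O2–C3. Enal A4 reacts as a 1-oxadiene with ketene acetal A5 in an inverse-demand hetero-Diels–Alder reaction to give dihydropyran A6.
- For: the C4 oxygen and the lactone oxidation level arrive with A5, so no late enolate oxidation of the acetal lactone is needed. On this point and on convergence it is stronger than the chosen route.
- Against: A4 is a 2-substituted enal with a quaternary group on the diene carbon. It is a hindered and weakly activated heterodiene, and it already contains the whole hydroazulene, whose construction the step does not address. The step must control both the face at C5 and the endo or exo placement at C4. C8 is created afterwards by protonation of the enol ether next to the quaternary carbon, the C6 carboxyl still has to be made by deprotection and oxidation, and the silyl ortho ester is hydrolytically fragile.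
- Comparison: the chosen route sets C8 and C5 together in a ring closure steered by C6 and spends its key step on the carbocycle.

Alternative 3: The tetrahydrofuran is cut at O7–C6 and C6–C5. A divalent copper bis(1,3-diketonate) catalyst (CuL2 type) and diazo ester A8 generate the oxonium ylide at the ring oxygen of dihydropyran acetal A7; its [2,3] shift contracts the ring to tetrahydrofuran A9.
- For: C6 with its ester and the C5–C6 bond are made in one step from a two-carbon reagent through a cyclic transition state. For the tetrahydrofuran itself it is as strong as the chosen route, and more direct for the C6 ester.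
- Against: intermolecular ylide formation must select the ring oxygen over the methoxy oxygen and over cyclopropanation of the ring alkene, and the [1,2] shift competes. The vinyl group must still be oxidised to the acetoxy acid with acyclic control at C4. A9 carries a ketone where a hindered methylenation would come late. The bond between the quaternary carbon and the pyran in A7 must be made elsewhere.
- Comparison: the chosen route gets the C6 centre from the chiral pool and uses it to steer C5 and C8, and its key step supplies the quaternary centre and the methylene group, which this alternative leaves open.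

Key step: step 10

Assumption: 2 and 26 are taken as commercially available, and centres that are later destroyed or equilibrated (C2 of 13, the carbinol of 15 and 16, the acetal centres of 20 and 35–37, the CHBr centre of 35, the enol ether geometry of 25) are carried as mixtures.

## Steps

Step 1
Reactants: 1 isobutyronitrile; 2 5-bromo-2-methylpent-1-ene
Product: 3 2,2,6-trimethylhept-6-enenitrile
Conditions: LiN(iPr)2, THF, −78 °C; then 2, −78 °C → rt
Reagents that add atoms: none
Why: SN2 alkylation of the lithiated nitrile with a primary bromide installs the gem-dimethyl quaternary carbon; the remote alkene is inert.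

Step 2
Reactants: 3 2,2,6-trimethylhept-6-enenitrile
Product: 4 2,2,6-trimethylhept-6-enal
Conditions: iBu2AlH, CH2Cl2, −78 → 0 °C; then 1 M HCl, 0 °C
Reagents that add atoms: water, O
Why: Half-reduction of the hindered nitrile stops at the aluminium imine, which is hydrolysed to the aldehyde on work-up; the α-quaternary aldehyde cannot enolise.

Step 3
Reactants: 4 2,2,6-trimethylhept-6-enal
Product: 5 (3E)-5,5,9-trimethyldeca-3,9-dien-2-one
Conditions: Ph3P=CHC(O)CH3, PhMe, 110 °C
Reagents that add atoms: 1-(triphenylphosphoranylidene)propan-2-one, CC(=O)C=P(c1ccccc1)(c1ccccc1)c1ccccc1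
Why: Wittig olefination with the stabilised acetonyl ylide should give the (E)-enone; the non-enolisable aldehyde tolerates the heating that a neopentyl carbonyl needs.

Step 4
Reactants: 5 (3E)-5,5,9-trimethyldeca-3,9-dien-2-one
Product: 6 (2R,3E)-5,5,9-trimethyldeca-3,9-dien-2-ol
Conditions: (S)-2-methyl-CBS-oxazaborolidine [(3aS)-1-methyl-3,3-diphenyltetrahydro-1H,3H-pyrrolo[1,2-c][1,3,2]oxazaborole] (0.2 equiv), catecholborane, PhMe, −78 °C
Reagents that add atoms: none
Why: CBS reduction; the alkenyl group acts as the large substituent, as the aryl group does in aryl methyl ketones, so the (S)-catalyst should deliver the (R)-carbinol. Catecholborane at −78 °C does not hydroborate the terminal alkene.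

Step 5
Reactants: 6 (2R,3E)-5,5,9-trimethyldeca-3,9-dien-2-ol
Product: 7 methyl (3R,4E)-3-(2,6-dimethylhept-6-en-2-yl)hex-4-enoate
Conditions: MeC(OMe)3, EtCO2H (cat.), xylene, 140 °C (sealed tube)
Reagents that add atoms: trimethyl orthoacetate, COC(C)(OC)OC
Why: Johnson–Claisen rearrangement through a chair transition state with the carbinol methyl group equatorial transfers the carbinol configuration suprafacially to the new C–C bond. The (R,E)-alcohol should thus give the (3R)-ester with an (E)-propenyl group; [3,3] shifts form bonds next to quaternary carbons readily.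

Step 6
Reactants: 7 methyl (3R,4E)-3-(2,6-dimethylhept-6-en-2-yl)hex-4-enoate
Product: 8 methyl 2-[(1R)-3,7,7-trimethylcyclohept-2-en-1-yl]acetate
Conditions: second-generation Grubbs catalyst, RuCl2(=CHPh)(PCy3)(H2IMes) (5 mol %), CH2Cl2 (0.01 M), 40 °C
Reagents that add atoms: none
Why: Ring-closing metathesis of the propenyl group with the 1,1-disubstituted alkene closes the seven-membered ring with its trisubstituted alkene, helped by the gem-dimethyl group; propene is lost and the stereocentre is not touched.

Step 7
Reactants: 8 methyl 2-[(1R)-3,7,7-trimethylcyclohept-2-en-1-yl]acetate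
Product: 9 2-[(1R)-3,7,7-trimethylcyclohept-2-en-1-yl]acetic acid
Conditions: LiOH, THF/MeOH/H2O, rt; then 1 M HCl to pH 3
Reagents that add atoms: lithium hydroxide, [Li+].[OH-]
Why: Saponification of an unhindered methyl ester; the stereocentre is β to the carboxyl group and cannot epimerise.

Step 8
Reactants: 9 2-[(1R)-3,7,7-trimethylcyclohept-2-en-1-yl]acetic acid
Product: 11 methyl 3-oxo-4-[(1R)-3,7,7-trimethylcyclohept-2-en-1-yl]butanoate, via acyl imidazolide 10 (not isolated)
Conditions: 1,1′-carbonyldiimidazole, THF, rt; then Mg(O2CCH2CO2Me)2, THF, rt → 45 °C; 1 M HCl work-up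
Reagents that add atoms: 1,1′-carbonyldiimidazole, O=C(n1ccnc1)n1ccnc1 (imidazolyl group of 10 only); magnesium bis(methyl malonate), COC(=O)CC(=O)[O-].COC(=O)CC(=O)[O-].[Mg+2]
Why: Masamune–Brooks chain extension: the acyl imidazolide is C-acylated by the magnesium malonate half-ester and decarboxylation gives the β-keto ester under near-neutral conditions.

Step 9
Reactants: 11 methyl 3-oxo-4-[(1R)-3,7,7-trimethylcyclohept-2-en-1-yl]butanoate; 12 2-bromoethyl acetate
Product: 13 methyl 2-[2-(acetyloxy)ethyl]-3-oxo-4-[(1R)-3,7,7-trimethylcyclohept-2-en-1-yl]butanoate (C2 epimers)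
Conditions: K2CO3, NaI (cat.), acetone, 56 °C
Reagents that add atoms: none
Why: C-alkylation of the β-keto ester enolate with the primary halide under carbonate conditions, which spare the acetate; the new centre becomes a planar radical in the next step, so its configuration does not matter.

Step 10
Reactants: 13 methyl 2-[2-(acetyloxy)ethyl]-3-oxo-4-[(1R)-3,7,7-trimethylcyclohept-2-en-1-yl]butanoate
Product: 14 methyl (1R,3aR,8aS)-1-[2-(acetyloxy)ethyl]-4,4-dimethyl-8-methylidene-2-oxodecahydroazulene-1-carboxylate
Conditions: Mn(OAc)3·2H2O (2.2 equiv), Cu(OAc)2·H2O (1 equiv), AcOH (degassed), 50 °C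
Reagents that add atoms: none
Why: Mn(OAc)3 forms the manganese enolate of the α-substituted β-keto ester and oxidises it to the α-keto ester radical, which adds to the unsubstituted alkene carbon C2 of the cycloheptene and leaves a tertiary radical at C3. Cu(OAc)2 captures this radical as an alkylcopper species that eliminates a β-hydrogen toward the methyl group, the least hindered and statistically favoured direction, to give the exocyclic methylene; the copper is reoxidised by Mn(OAc)3. The closest known reaction type is the Mn(OAc)3/Cu(OAc)2 oxidative free-radical cyclisation of unsaturated α-alkyl β-keto esters with oxidative termination. The cyclopentanone closes in the 5-exo-trig mode; 6-endo attack would have to take place at the methyl-bearing alkene carbon and would give a secondary radical. C8a′ is set by the tether: the chain on the (R)-configured ring carbon can reach only the adjacent alkene face, so the ring fusion is cis. C1′ is set in the same transition state: the sp3 acetoxyethyl arm is expected to turn away from the seven-membered ring (convex face), while the planar ester, conjugated with the radical, lies over it. The α-substituent and the quaternary product centre prevent further oxidation. The step needs 5-exo regioselectivity (secured by the alkene substitution), cis fusion (secured by the tether), the arm on the convex face and termination toward the methyl group (both biased but not enforced).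

Step 11
Reactants: 14 methyl (1R,3aR,8aS)-1-[2-(acetyloxy)ethyl]-4,4-dimethyl-8-methylidene-2-oxodecahydroazulene-1-carboxylate
Product: 15 methyl (1R,3aR,8aS)-1-[2-(acetyloxy)ethyl]-2-hydroxy-4,4-dimethyl-8-methylidenedecahydroazulene-1-carboxylate (C2 epimers)
Conditions: NaBH4, MeOH, −20 → 0 °C
Reagents that add atoms: none
Why: Borohydride reduces the ketone and leaves the ester and, at low temperature, the acetate; the carbinol configuration is irrelevant because this carbon is deoxygenated.

Step 12
Reactants: 15 methyl (1R,3aR,8aS)-1-[2-(acetyloxy)ethyl]-2-hydroxy-4,4-dimethyl-8-methylidenedecahydroazulene-1-carboxylate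
Product: 16 methyl (1R,3aR,8aS)-1-[2-(acetyloxy)ethyl]-2-[(1H-imidazol-1-ylcarbonothioyl)oxy]-4,4-dimethyl-8-methylidenedecahydroazulene-1-carboxylate
Conditions: 1,1′-thiocarbonyldiimidazole, 4-(dimethylamino)pyridine (cat.), ClCH2CH2Cl, 80 °C
Reagents that add atoms: 1,1′-thiocarbonyldiimidazole, S=C(n1ccnc1)n1ccnc1
Why: Thioacylation of the hindered secondary alcohol under neutral conditions prepares the Barton–McCombie substrate without exposing the β-hydroxy ester to base (retro-aldol cleavage).

Step 13
Reactants: 16 methyl (1R,3aR,8aS)-1-[2-(acetyloxy)ethyl]-2-[(1H-imidazol-1-ylcarbonothioyl)oxy]-4,4-dimethyl-8-methylidenedecahydroazulene-1-carboxylate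
Product: 17 methyl (1R,3aR,8aS)-1-[2-(acetyloxy)ethyl]-4,4-dimethyl-8-methylidenedecahydroazulene-1-carboxylate
Conditions: Bu3SnH, azobisisobutyronitrile (cat.), PhMe, 110 °C
Reagents that add atoms: none
Why: Barton–McCombie deoxygenation: the stannyl radical adds to the thiocarbonyl group and the secondary ring radical is reduced by Bu3SnH; the methylene group is reachable only by 4-exo or 5-endo closure and should stay intact.

Step 14
Reactants: 17 methyl (1R,3aR,8aS)-1-[2-(acetyloxy)ethyl]-4,4-dimethyl-8-methylidenedecahydroazulene-1-carboxylate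
Product: 19 (1R,3aR,8aS)-4,4-dimethyl-8-methylidenedecahydrospiro[azulene-1,3′-oxolan]-2′-one (lactone carbonyl on the concave face), via hydroxy ester 18 (not isolated)
Conditions: K2CO3, MeOH, rt
Reagents that add atoms: none
Why: Methanolysis of the acetate frees the primary alcohol, which lactonises onto the neighbouring ester (five-membered ring, favoured by the quaternary carbon); with the ketone gone no retro-Claisen pathway is open.

Step 15
Reactants: 19 (1R,3aR,8aS)-4,4-dimethyl-8-methylidenedecahydrospiro[azulene-1,3′-oxolan]-2′-one
Product: 20 (1R,3aR,8aS)-4,4-dimethyl-8-methylidenedecahydrospiro[azulene-1,3′-oxolan]-2′-ol (both anomers)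
Conditions: iBu2AlH, CH2Cl2, −78 °C; aq. potassium sodium tartrate
Reagents that add atoms: none
Why: Half-reduction of the hindered γ-lactone; the tetrahedral aluminate is stable at −78 °C and gives the lactol on work-up.

Step 16
Reactants: 20 (1R,3aR,8aS)-4,4-dimethyl-8-methylidenedecahydrospiro[azulene-1,3′-oxolan]-2′-ol
Product: 22 2-[(1S,3aR,8aS)-1,4,4-trimethyl-8-methylidenedecahydroazulen-1-yl]ethan-1-ol, via hydrazone 21 (not isolated)
Conditions: N2H4·H2O, KOH, diethylene glycol, 130 °C then 200 °C, argon
Reagents that add atoms: hydrazine hydrate, NN.O (nitrogen atoms of 21 only)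
Why: Wolff–Kishner reduction (Huang-Minlon procedure): the lactol opens to the hydroxy aldehyde, whose hydrazone loses N2 to give the C1′ methyl group and the free primary alcohol in one operation. The neopentyl aldehyde cannot enolise, and the isolated alkene tolerates hydroxide when air is excluded so that no diimide forms.

Step 17
Reactants: 22 2-[(1S,3aR,8aS)-1,4,4-trimethyl-8-methylidenedecahydroazulen-1-yl]ethan-1-ol
Product: 23 2-[(1S,3aR,8aS)-1,4,4-trimethyl-8-methylidenedecahydroazulen-1-yl]acetaldehyde
Conditions: DMP [1,1,1-triacetoxy-1,1-dihydro-1,2-benziodoxol-3(1H)-one], CH2Cl2, 0 °C → rt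
Reagents that add atoms: none
Why: Periodinane oxidation of the primary alcohol stops at the aldehyde under conditions too weakly acidic to move the methylene group.

Step 18
Reactants: 23 2-[(1S,3aR,8aS)-1,4,4-trimethyl-8-methylidenedecahydroazulen-1-yl]acetaldehyde
Product: 24 (1S,3aR,8aS)-1-(2,2-dimethoxyethyl)-1,4,4-trimethyl-8-methylidenedecahydroazulene
Conditions: HC(OMe)3, pyridinium p-toluenesulfonate (cat.), MeOH, rt
Reagents that add atoms: trimethyl orthoformate, COC(OC)OC
Why: Acetalisation driven by the orthoformate; the pyridinium salt is too weak an acid to protonate the alkene.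

Step 19
Reactants: 24 (1S,3aR,8aS)-1-(2,2-dimethoxyethyl)-1,4,4-trimethyl-8-methylidenedecahydroazulene
Product: 25 (1R,3aR,8aS)-1-(2-methoxyethenyl)-1,4,4-trimethyl-8-methylidenedecahydroazulene (E/Z mixture)
Conditions: Me3SiOTf, iPr2NEt, CH2Cl2, −20 °C → rt
Reagents that add atoms: none
Why: The silyl triflate ionises the acetal and the amine removes the α-proton (acetal to enol ether elimination); the medium stays basic, so the methylene group is safe.

Step 20
Reactants: 26 (3R)-3-hydroxyoxolan-2-one
Product: 28 methyl (2R)-2-hydroxy-4-(phenylselanyl)butanoate, via sodium carboxylate 27 (not isolated)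
Conditions: PhSeNa [from (PhSe)2, Na, THF], DMF, 100 °C; then MeI, rt
Reagents that add atoms: sodium benzeneselenolate (from diphenyl diselenide, c1ccc(cc1)[Se][Se]c1ccccc1), [Na+].[Se-]c1ccccc1; iodomethane, CI
Why: The selenolate opens the γ-lactone by SN2 attack at the O–CH2 carbon, remote from the stereocentre, and the carboxylate is methylated in the same flask; the selenolate is too weak a base to form the alkoxide, so O-methylation is not expected.

Step 21
Reactants: 28 methyl (2R)-2-hydroxy-4-(phenylselanyl)butanoate
Product: 30 methyl (2R)-2-hydroxybut-3-enoate, via selenoxide 29 (not isolated)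
Conditions: H2O2 (30 % aq.), THF, 0 °C; then 50 °C
Reagents that add atoms: hydrogen peroxide, OO (oxygen atom of 29 only)
Why: Oxidation to the selenoxide and thermal syn-elimination give the terminal alkene; elimination can only go toward C3 and leaves the carbinol centre untouched.

Step 22
Reactants: 31 prop-2-enoyl chloride; 32 2-(trimethylsilyl)ethan-1-ol
Product: 33 2-(trimethylsilyl)ethyl prop-2-enoate
Conditions: Et3N, CH2Cl2, 0 °C
Reagents that add atoms: none
Why: Acylation of the primary alcohol by the acid chloride with an amine base.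

Step 23
Reactants: 30 methyl (2R)-2-hydroxybut-3-enoate; 33 2-(trimethylsilyl)ethyl prop-2-enoate
Product: 34 5-methyl 1-[2-(trimethylsilyl)ethyl] (2E,4R)-4-hydroxypent-2-enedioate
Conditions: second-generation Hoveyda–Grubbs catalyst, RuCl2(=CH-C6H4-2-OiPr)(H2IMes) (5 mol %), 33 (3 equiv), CH2Cl2, 40 °C
Reagents that add atoms: none
Why: Cross-metathesis of the allylic alcohol with an excess of the acrylate, which homodimerises slowly, should give the (E)-γ-hydroxy enoate; the stereocentre is not involved.

Step 24
Reactants: 25 (1R,3aR,8aS)-1-(2-methoxyethenyl)-1,4,4-trimethyl-8-methylidenedecahydroazulene; 34 5-methyl 1-[2-(trimethylsilyl)ethyl] (2E,4R)-4-hydroxypent-2-enedioate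
Product: 35 5-methyl 1-[2-(trimethylsilyl)ethyl] (2E,4R)-4-{2-bromo-1-methoxy-2-[(1R,3aR,8aS)-1,4,4-trimethyl-8-methylidenedecahydroazulen-1-yl]ethoxy}pent-2-enedioate (epimers at the CHBr and acetal carbons)
Conditions: N-bromosuccinimide, CH2Cl2, −78 → −20 °C
Reagents that add atoms: N-bromosuccinimide, O=C1CCC(=O)N1Br
Why: Bromoetherification: the electron-rich enol ether takes up bromine far faster than the 1,1-disubstituted alkene at low temperature, and the α-bromo oxocarbenium ion is captured by the hydroxyl of 34. Both new centres are later removed or equilibrated.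

Step 25
Reactants: 35 5-methyl 1-[2-(trimethylsilyl)ethyl] (2E,4R)-4-{2-bromo-1-methoxy-2-[(1R,3aR,8aS)-1,4,4-trimethyl-8-methylidenedecahydroazulen-1-yl]ethoxy}pent-2-enedioate
Product: 36 methyl (2R,3R,4R)-5-methoxy-3-{2-oxo-2-[2-(trimethylsilyl)ethoxy]ethyl}-4-[(1R,3aR,8aS)-1,4,4-trimethyl-8-methylidenedecahydroazulen-1-yl]oxolane-2-carboxylate (both C5 epimers)
Conditions: Bu3SnH (slow addition), azobisisobutyronitrile (cat.), PhH (0.01 M), 80 °C
Reagents that add atoms: none
Why: Ueno–Stork 5-exo-trig radical cyclisation: the secondary radical at the future C8 adds to the β-carbon of the enoate through a chair-like transition state in which the hydroazulenyl group and the C6 ester are pseudo-equatorial. This places the acetate arm cis to the hydroazulenyl group and trans to the ester, so the C6 centre of 34 sets C5 and C8; the α-ester radical is then reduced by Bu3SnH.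

Step 26
Reactants: 36 methyl (2R,3R,4R)-5-methoxy-3-{2-oxo-2-[2-(trimethylsilyl)ethoxy]ethyl}-4-[(1R,3aR,8aS)-1,4,4-trimethyl-8-methylidenedecahydroazulen-1-yl]oxolane-2-carboxylate
Product: 37 [(2R,3R,4R)-5-methoxy-2-(methoxycarbonyl)-4-[(1R,3aR,8aS)-1,4,4-trimethyl-8-methylidenedecahydroazulen-1-yl]oxolan-3-yl]acetic acid (both C5 epimers)
Conditions: Bu4NF, THF, 0 °C → rt; aq. NH4Cl
Reagents that add atoms: none
Why: Fluoride-induced fragmentation of the 2-(trimethylsilyl)ethyl ester frees the acid without acid or hydroxide, so the methyl ester, the acetal and the methylene group are untouched.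

Step 27
Reactants: 37 [(2R,3R,4R)-5-methoxy-2-(methoxycarbonyl)-4-[(1R,3aR,8aS)-1,4,4-trimethyl-8-methylidenedecahydroazulen-1-yl]oxolan-3-yl]acetic acid
Product: 38 methyl (1S,5R,6R,8R)-3-oxo-8-[(1R,3aR,8aS)-1,4,4-trimethyl-8-methylidenedecahydroazulen-1-yl]-2,7-dioxabicyclo[3.2.1]octane-6-carboxylate
Conditions: pyridinium p-toluenesulfonate (cat.), 4 Å molecular sieves, PhMe, 70 °C
Reagents that add atoms: none
Why: Mild acid ionises the methyl acetal to the oxocarbenium ion, which the cis carboxylic acid traps as the six-membered lactone; the acetal centre equilibrates, so both epimers converge, and removal of methanol drives the exchange.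

Step 28
Reactants: 38 methyl (1S,5R,6R,8R)-3-oxo-8-[(1R,3aR,8aS)-1,4,4-trimethyl-8-methylidenedecahydroazulen-1-yl]-2,7-dioxabicyclo[3.2.1]octane-6-carboxylate
Product: 39 methyl (1S,4S,5S,6R,8R)-4-hydroxy-3-oxo-8-[(1R,3aR,8aS)-1,4,4-trimethyl-8-methylidenedecahydroazulen-1-yl]-2,7-dioxabicyclo[3.2.1]octane-6-carboxylate
Conditions: KN(SiMe3)2, THF, −78 °C; then 2-(phenylsulfonyl)-3-phenyloxaziridine, −78 °C; AcOH quench
Reagents that add atoms: 2-(phenylsulfonyl)-3-phenyloxaziridine, O=S(=O)(N1OC1c1ccccc1)c1ccccc1
Why: Enolate hydroxylation: the bridged δ-lactone CH2 is more acidic and more accessible than the tertiary α-alkoxy ester CH at C6. The oxaziridine should attack from the side of the O7–C6 bridge because the other face is covered by the hydroazulenyl group on C8, which gives the (4S)-alcohol.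

Step 29
Reactants: 39 methyl (1S,4S,5S,6R,8R)-4-hydroxy-3-oxo-8-[(1R,3aR,8aS)-1,4,4-trimethyl-8-methylidenedecahydroazulen-1-yl]-2,7-dioxabicyclo[3.2.1]octane-6-carboxylate
Product: 40 methyl (1S,4S,5R,6R,8R)-4-(acetyloxy)-3-oxo-8-[(1R,3aR,8aS)-1,4,4-trimethyl-8-methylidenedecahydroazulen-1-yl]-2,7-dioxabicyclo[3.2.1]octane-6-carboxylate
Conditions: Ac2O, pyridine, 4-(dimethylamino)pyridine (cat.), CH2Cl2, 0 °C
Reagents that add atoms: acetic anhydride, CC(=O)OC(C)=O
Why: Acetylation of the secondary alcohol under weakly basic, non-nucleophilic conditions that the lactone acetal tolerates; no stereocentre is touched.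

## Compound list

1 | isobutyronitrile | CC(C)C#N | starting material
2 | 5-bromo-2-methylpent-1-ene | C=C(C)CCCBr | starting material
3 | 2,2,6-trimethylhept-6-enenitrile | C=C(C)CCCC(C)(C)C#N | intermediate
4 | 2,2,6-trimethylhept-6-enal | C=C(C)CCCC(C)(C)C=O | intermediate
5 | (3E)-5,5,9-trimethyldeca-3,9-dien-2-one | CC(=O)/C=C/C(C)(C)CCCC(C)=C | intermediate
6 | (2R,3E)-5,5,9-trimethyldeca-3,9-dien-2-ol | C[C@@H](O)/C=C/C(C)(C)CCCC(C)=C | intermediate
7 | methyl (3R,4E)-3-(2,6-dimethylhept-6-en-2-yl)hex-4-enoate | COC(=O)C[C@H](/C=C/C)C(C)(C)CCCC(C)=C | intermediate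
8 | methyl 2-[(1R)-3,7,7-trimethylcyclohept-2-en-1-yl]acetate | CC1=C[C@@H](CC(=O)OC)C(C)(C)CCC1 | intermediate
9 | 2-[(1R)-3,7,7-trimethylcyclohept-2-en-1-yl]acetic acid | CC1=C[C@@H](CC(=O)O)C(C)(C)CCC1 | intermediate
10 | 1-(1H-imidazol-1-yl)-2-[(1R)-3,7,7-trimethylcyclohept-2-en-1-yl]ethan-1-one (acyl imidazolide) | CC1=C[C@@H](CC(=O)n2ccnc2)C(C)(C)CCC1 | intermediate
11 | methyl 3-oxo-4-[(1R)-3,7,7-trimethylcyclohept-2-en-1-yl]butanoate | CC1=C[C@@H](CC(=O)CC(=O)OC)C(C)(C)CCC1 | intermediate
12 | 2-bromoethyl acetate | CC(=O)OCCBr | starting material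
13 | methyl 2-[2-(acetyloxy)ethyl]-3-oxo-4-[(1R)-3,7,7-trimethylcyclohept-2-en-1-yl]butanoate (C2 epimers) | CC1=C[C@@H](CC(=O)C(CCOC(C)=O)C(=O)OC)C(C)(C)CCC1 | intermediate
14 | methyl (1R,3aR,8aS)-1-[2-(acetyloxy)ethyl]-4,4-dimethyl-8-methylidene-2-oxodecahydroazulene-1-carboxylate (cis-fused; arm on the face of the ring-fusion hydrogens) | C=C1CCCC(C)(C)[C@@H]2CC(=O)[C@@](C(=O)OC)(CCOC(C)=O)[C@H]12 | intermediate
15 | methyl (1R,3aR,8aS)-1-[2-(acetyloxy)ethyl]-2-hydroxy-4,4-dimethyl-8-methylidenedecahydroazulene-1-carboxylate (C2 epimers) | C=C1CCCC(C)(C)[C@@H]2CC(O)[C@@](C(=O)OC)(CCOC(C)=O)[C@H]12 | intermediate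
16 | methyl (1R,3aR,8aS)-1-[2-(acetyloxy)ethyl]-2-[(1H-imidazol-1-ylcarbonothioyl)oxy]-4,4-dimethyl-8-methylidenedecahydroazulene-1-carboxylate | C=C1CCCC(C)(C)[C@@H]2CC(OC(=S)n3ccnc3)[C@@](C(=O)OC)(CCOC(C)=O)[C@H]12 | intermediate
17 | methyl (1R,3aR,8aS)-1-[2-(acetyloxy)ethyl]-4,4-dimethyl-8-methylidenedecahydroazulene-1-carboxylate | C=C1CCCC(C)(C)[C@@H]2CC[C@@](C(=O)OC)(CCOC(C)=O)[C@H]12 | intermediate
18 | methyl (1R,3aR,8aS)-1-(2-hydroxyethyl)-4,4-dimethyl-8-methylidenedecahydroazulene-1-carboxylate | C=C1CCCC(C)(C)[C@@H]2CC[C@@](C(=O)OC)(CCO)[C@H]12 | intermediate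
19 | (1R,3aR,8aS)-4,4-dimethyl-8-methylidenedecahydrospiro[azulene-1,3′-oxolan]-2′-one | C=C1CCCC(C)(C)[C@@H]2CC[C@@]3(CCOC3=O)[C@H]12 | intermediate
20 | (1R,3aR,8aS)-4,4-dimethyl-8-methylidenedecahydrospiro[azulene-1,3′-oxolan]-2′-ol (both anomers) | C=C1CCCC(C)(C)[C@@H]2CC[C@@]3(CCOC3O)[C@H]12 | intermediate
21 | hydrazone of (1R,3aR,8aS)-1-(2-hydroxyethyl)-4,4-dimethyl-8-methylidenedecahydroazulene-1-carbaldehyde | C=C1CCCC(C)(C)[C@@H]2CC[C@@](C=NN)(CCO)[C@H]12 | intermediate
22 | 2-[(1S,3aR,8aS)-1,4,4-trimethyl-8-methylidenedecahydroazulen-1-yl]ethan-1-ol | C=C1CCCC(C)(C)[C@@H]2CC[C@@](C)(CCO)[C@H]12 | intermediate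
23 | 2-[(1S,3aR,8aS)-1,4,4-trimethyl-8-methylidenedecahydroazulen-1-yl]acetaldehyde | C=C1CCCC(C)(C)[C@@H]2CC[C@@](C)(CC=O)[C@H]12 | intermediate
24 | (1S,3aR,8aS)-1-(2,2-dimethoxyethyl)-1,4,4-trimethyl-8-methylidenedecahydroazulene | C=C1CCCC(C)(C)[C@@H]2CC[C@@](C)(CC(OC)OC)[C@H]12 | intermediate
25 | (1R,3aR,8aS)-1-(2-methoxyethenyl)-1,4,4-trimethyl-8-methylidenedecahydroazulene (E/Z mixture) | C=C1CCCC(C)(C)[C@@H]2CC[C@@](C)(C=COC)[C@H]12 | intermediate
26 | (3R)-3-hydroxyoxolan-2-one | O=C1OCC[C@H]1O | starting material
27 | sodium (2R)-2-hydroxy-4-(phenylselanyl)butanoate | [Na+].[O-]C(=O)[C@H](O)CC[Se]c1ccccc1 | intermediate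
28 | methyl (2R)-2-hydroxy-4-(phenylselanyl)butanoate | COC(=O)[C@H](O)CC[Se]c1ccccc1 | intermediate
29 | methyl (2R)-2-hydroxy-4-(phenylseleninyl)butanoate | COC(=O)[C@H](O)CC[Se](=O)c1ccccc1 | intermediate
30 | methyl (2R)-2-hydroxybut-3-enoate | COC(=O)[C@H](O)C=C | intermediate
31 | prop-2-enoyl chloride | C=CC(=O)Cl | starting material
32 | 2-(trimethylsilyl)ethan-1-ol | C[Si](C)(C)CCO | starting material
33 | 2-(trimethylsilyl)ethyl prop-2-enoate | C=CC(=O)OCC[Si](C)(C)C | intermediate
34 | 5-methyl 1-[2-(trimethylsilyl)ethyl] (2E,4R)-4-hydroxypent-2-enedioate | COC(=O)[C@H](O)/C=C/C(=O)OCC[Si](C)(C)C | intermediate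
35 | 5-methyl 1-[2-(trimethylsilyl)ethyl] (2E,4R)-4-{2-bromo-1-methoxy-2-[(1R,3aR,8aS)-1,4,4-trimethyl-8-methylidenedecahydroazulen-1-yl]ethoxy}pent-2-enedioate (epimers at the CHBr and acetal carbons) | C=C1CCCC(C)(C)[C@@H]2CC[C@@](C)(C(Br)C(OC)O[C@@H](C(=O)OC)/C=C/C(=O)OCC[Si](C)(C)C)[C@H]12 | intermediate
36 | methyl (2R,3R,4R)-5-methoxy-3-{2-oxo-2-[2-(trimethylsilyl)ethoxy]ethyl}-4-[(1R,3aR,8aS)-1,4,4-trimethyl-8-methylidenedecahydroazulen-1-yl]oxolane-2-carboxylate (both C5 epimers) | C=C1CCCC(C)(C)[C@@H]2CC[C@@](C)([C@@H]3C(OC)O[C@@H](C(=O)OC)[C@@H]3CC(=O)OCC[Si](C)(C)C)[C@H]12 | intermediate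
37 | [(2R,3R,4R)-5-methoxy-2-(methoxycarbonyl)-4-[(1R,3aR,8aS)-1,4,4-trimethyl-8-methylidenedecahydroazulen-1-yl]oxolan-3-yl]acetic acid (both C5 epimers) | C=C1CCCC(C)(C)[C@@H]2CC[C@@](C)([C@@H]3C(OC)O[C@@H](C(=O)OC)[C@@H]3CC(=O)O)[C@H]12 | intermediate
38 | methyl (1S,5R,6R,8R)-3-oxo-8-[(1R,3aR,8aS)-1,4,4-trimethyl-8-methylidenedecahydroazulen-1-yl]-2,7-dioxabicyclo[3.2.1]octane-6-carboxylate | C=C1CCCC(C)(C)[C@@H]2CC[C@@](C)([C@@H]3[C@@H]4OC(=O)C[C@H]3[C@H](C(=O)OC)O4)[C@H]12 | intermediate
39 | methyl (1S,4S,5S,6R,8R)-4-hydroxy-3-oxo-8-[(1R,3aR,8aS)-1,4,4-trimethyl-8-methylidenedecahydroazulen-1-yl]-2,7-dioxabicyclo[3.2.1]octane-6-carboxylate | C=C1CCCC(C)(C)[C@@H]2CC[C@@](C)([C@@H]3[C@@H]4OC(=O)[C@@H](O)[C@H]3[C@H](C(=O)OC)O4)[C@H]12 | intermediate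
40 | methyl (1S,4S,5R,6R,8R)-4-(acetyloxy)-3-oxo-8-[(1R,3aR,8aS)-1,4,4-trimethyl-8-methylidenedecahydroazulen-1-yl]-2,7-dioxabicyclo[3.2.1]octane-6-carboxylate | C=C1CCCC(C)(C)[C@@H]2CC[C@@](C)([C@@H]3[C@@H]4OC(=O)[C@@H](OC(C)=O)[C@H]3[C@H](C(=O)OC)O4)[C@H]12 | target

## Step count and least certain steps

Total step count: 29. Longest linear sequence: 25 steps (steps 1–19 and 24–29); the fragment 34 is made in four steps (20–23).

Step 10 (key step). The most likely failure is poor facial discrimination at the radical carbon, so that the ester rather than the acetoxyethyl arm takes the convex site. The two groups differ little in size and nothing but the shape of the transition state separates them. Termination may also stray: elimination into the ring, or ionisation of the tertiary centre followed by lactonisation with the ester that lies on the same face. The fallback sets out from 11 and returns at 25.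
- Methylation of 11 (MeI, K2CO3) gives the α-methyl keto ester F1.
- The same Mn(OAc)3/Cu(OAc)2 cyclisation gives the hydroazulenone F2, in which the small methyl group takes the concave site and the ester the convex one, away from the tertiary radical centre.
- Borohydride reduction gives the alcohol F3, thioacylation the thiocarbamate F4, and tin hydride deoxygenation the ester F5.
- LiAlH4 gives the neopentyl alcohol F6 and periodinane oxidation the aldehyde F7.
- Wittig methoxymethylenation (Ph3P=CHOMe) converts F7 into enol ether 25, because the ester carbon now becomes the first carbon of the side chain.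

Step 25. The radical at the future C8 sits next to the quaternary carbon. Its attack on the enoate may show poor facial selectivity if the bias of that centre opposes the chair transition state, and the hindered radical may be reduced before it closes. The fallback relies on thermodynamic control; it sets out from 37, carried as the C8 epimer mixture, and returns at 38.
- Aqueous acetic acid in THF hydrolyses the methyl acetal to the lactol acid F9.
- F9 is heated with piperidinium acetate and molecular sieves in toluene. The ring-opened aldehyde epimerises at C8 through its enamine.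
- Closure to the lactone acetal withdraws the epimer whose hydroazulenyl group lies over the flat lactone bridge and away from the exo ester at C6, which is 38.

Step 24. Bromine may be transferred to the exocyclic alkene, or the hindered α-bromo oxocarbenium ion may be captured slowly by the weakly nucleophilic α-hydroxy ester 34, so that succinimide or water adds in its place. The fallback sets out from 25 and returns at 35.
- N-Bromosuccinimide in methanol gives the α-bromo dimethyl acetal F8, the solvent capturing the cation efficiently.
- Et3SiOTf and 2,4,6-collidine convert one methoxy group of F8 into a collidinium leaving group, which 34 displaces under non-acidic conditions to give 35.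

Step 28. Deprotonation may compete at C6 (epimerisation or oxidation next to the methyl ester), or the lactone enolate may fragment with loss of the acetal oxygen. The fallback places the C4 oxygen in the radical step; it sets out from 35 and returns at 40.
- Cyclisation of 35 with Bu3SnH under dry air traps the α-ester radical with oxygen to give the hydroperoxide F10, which triphenylphosphine reduces to the hydroxy ester F11 (C4 epimers).
- Acetylation gives the acetate F12 and fluoride cleavage the acid F13.
- The closure of step 27 gives 40 together with its C4 epimer F14.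
- Brief exposure of F14 to triethylamine converts it into 40, because the acetoxy group avoids the lactone face covered by the hydroazulenyl group.

## Further compounds

F1 | step 10 | methyl 2-methyl-3-oxo-4-[(1R)-3,7,7-trimethylcyclohept-2-en-1-yl]butanoate (C2 epimers) | CC1=C[C@@H](CC(=O)C(C)C(=O)OC)C(C)(C)CCC1
F2 | step 10 | methyl (1S,3aR,8aS)-1,4,4-trimethyl-8-methylidene-2-oxodecahydroazulene-1-carboxylate | C=C1CCCC(C)(C)[C@@H]2CC(=O)[C@@](C)(C(=O)OC)[C@H]12
F3 | step 10 | methyl (1S,3aR,8aS)-2-hydroxy-1,4,4-trimethyl-8-methylidenedecahydroazulene-1-carboxylate (C2 epimers) | C=C1CCCC(C)(C)[C@@H]2CC(O)[C@@](C)(C(=O)OC)[C@H]12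
F4 | step 10 | methyl (1S,3aR,8aS)-2-[(1H-imidazol-1-ylcarbonothioyl)oxy]-1,4,4-trimethyl-8-methylidenedecahydroazulene-1-carboxylate | C=C1CCCC(C)(C)[C@@H]2CC(OC(=S)n3ccnc3)[C@@](C)(C(=O)OC)[C@H]12
F5 | step 10 | methyl 1,4,4-trimethyl-8-methylidenedecahydroazulene-1-carboxylate (cis-fused, ester on the face of the ring-fusion hydrogens) | C=C1CCCC(C)(C)[C@@H]2CC[C@@](C)(C(=O)OC)[C@H]12
F6 | step 10 | [1,4,4-trimethyl-8-methylidenedecahydroazulen-1-yl]methanol (configured as F5) | C=C1CCCC(C)(C)[C@@H]2CC[C@@](C)(CO)[C@H]12
F7 | step 10 | 1,4,4-trimethyl-8-methylidenedecahydroazulene-1-carbaldehyde (configured as F5) | C=C1CCCC(C)(C)[C@@H]2CC[C@@](C)(C=O)[C@H]12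
F8 | step 24 | (1R,3aR,8aS)-1-(1-bromo-2,2-dimethoxyethyl)-1,4,4-trimethyl-8-methylidenedecahydroazulene (CHBr epimers) | C=C1CCCC(C)(C)[C@@H]2CC[C@@](C)(C(Br)C(OC)OC)[C@H]12
F9 | step 25 | [(2R,3R)-5-hydroxy-2-(methoxycarbonyl)-4-[(1R,3aR,8aS)-1,4,4-trimethyl-8-methylidenedecahydroazulen-1-yl]oxolan-3-yl]acetic acid (epimers at C4 and C5 of the oxolane) | C=C1CCCC(C)(C)[C@@H]2CC[C@@](C)(C3C(O)O[C@@H](C(=O)OC)[C@@H]3CC(=O)O)[C@H]12
F10 | step 28 | α-hydroperoxy derivative of 36 (hydroperoxide on the CH next to the silylethyl ester, epimers) | C=C1CCCC(C)(C)[C@@H]2CC[C@@](C)([C@@H]3C(OC)O[C@@H](C(=O)OC)[C@@H]3C(OO)C(=O)OCC[Si](C)(C)C)[C@H]12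
F11 | step 28 | α-hydroxy derivative of 36 (epimers) | C=C1CCCC(C)(C)[C@@H]2CC[C@@](C)([C@@H]3C(OC)O[C@@H](C(=O)OC)[C@@H]3C(O)C(=O)OCC[Si](C)(C)C)[C@H]12
F12 | step 28 | α-acetoxy derivative of 36 (epimers) | C=C1CCCC(C)(C)[C@@H]2CC[C@@](C)([C@@H]3C(OC)O[C@@H](C(=O)OC)[C@@H]3C(OC(C)=O)C(=O)OCC[Si](C)(C)C)[C@H]12
F13 | step 28 | α-acetoxy derivative of 37 (epimers) | C=C1CCCC(C)(C)[C@@H]2CC[C@@](C)([C@@H]3C(OC)O[C@@H](C(=O)OC)[C@@H]3C(OC(C)=O)C(=O)O)[C@H]12
F14 | step 28 | C4 epimer of 40 | C=C1CCCC(C)(C)[C@@H]2CC[C@@](C)([C@@H]3[C@@H]4OC(=O)[C@H](OC(C)=O)[C@H]3[C@H](C(=O)OC)O4)[C@H]12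
A1 | alternative 1 | methyl 2-diazo-2-[5-(2-tert-butoxy-2-oxoethyl)-5-methylcyclopent-1-en-1-yl]acetate (configured as in A3) | COC(=O)C(=[N+]=[N-])C1=CCC[C@@]1(C)CC(=O)OC(C)(C)C
A2 | alternative 1 | 4-methylpenta-1,3-diene | CC(C)=CC=C
A3 | alternative 1 | bicyclo[5.3.0]decadiene ester with gem-dimethyl group | COC(=O)C1=C2[C@](C)(CC(=O)OC(C)(C)C)CC[C@H]2C(C)(C)C=CC1
A4 | alternative 2 | 5-[(4-methoxybenzyl)oxy]-4-[(triethylsilyl)oxy]-2-(1,4,4-trimethyl-8-methylidenedecahydroazulen-1-yl)pent-2-enal (configured as in A6) | C=C1CCCC(C)(C)[C@@H]2CC[C@@](C)(C(C=O)=C[C@@H](O[Si](CC)(CC)CC)COCc3ccc(OC)cc3)[C@H]12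
A5 | alternative 2 | tris(trimethylsilyloxy)ethene | C[Si](C)(C)OC=C(O[Si](C)(C)C)O[Si](C)(C)C
A6 | alternative 2 | 2,2,3-tris(trimethylsilyloxy)-3,4-dihydro-2H-pyran cycloadduct | C=C1CCCC(C)(C)[C@@H]2CC[C@@](C)(C3=COC(O[Si](C)(C)C)(O[Si](C)(C)C)[C@@H](O[Si](C)(C)C)[C@H]3[C@@H](O[Si](CC)(CC)CC)COCc4ccc(OC)cc4)[C@H]12
A7 | alternative 3 | 2-methoxy-3-(1,4,4-trimethyl-8-oxodecahydroazulen-1-yl)-3,6-dihydro-2H-pyran (configured as in A9) | O=C1CCCC(C)(C)[C@@H]2CC[C@@](C)([C@H]3C=CCO[C@@H]3OC)[C@H]12
A8 | alternative 3 | methyl diazoacetate | COC(=O)C=[N+]=[N-]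
A9 | alternative 3 | methyl 5-methoxy-4-(hydroazulenonyl)-3-vinyltetrahydrofuran-2-carboxylate | O=C1CCCC(C)(C)[C@@H]2CC[C@@](C)([C@@H]3[C@@H](OC)O[C@@H](C(=O)OC)[C@@H]3C=C)[C@H]12
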